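**Retrosynthetic overview**

1. Target ⇐ C15-selective saponification of the 15,18-dimethyl diester ⇐ 18-acid ⇐ 18-alcohol ⇐ 3β,18-diol (radical removal of the C3 oxygen).
2. Key disconnection, C4–C5 and C9–C10 together: one titanocene-chloride radical cascade on an acyclic (14S,15S)-epoxy alcohol closes ring A, then ring B, and ends as the C8=C17 methylene. The C3 oxygen only relays absolute configuration.
3. Epoxy alcohol ⇐ Sharpless epoxidation ⇐ SeO2 oxidation of the terminal E-methyl (the future C18) of a (3S)-dihydrogeranylgeranoate.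
4. C13 ⇐ CuH asymmetric conjugate reduction of methyl geranylgeranoate ⇐ HWE olefination of farnesylacetone.

Assumption: the SMILES is read as (4R,5R,9S,10R,13S), i.e. a normal labd-8(17)-ene with the methyl ester on the 4α (equatorial, C18) carbon and the free acid at C15; labdane numbering is used for ring compounds, and farnesylacetone is taken as the geometrically pure (5E,9E) isomer.

**Route**

Step 1
Reactants: 1 (5E,9E)-6,10,14-trimethylpentadeca-5,9,13-trien-2-one (farnesylacetone); 2 trimethyl phosphonoacetate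
Product: 4 methyl (2E,6E,10E)-3,7,11,15-tetramethylhexadeca-2,6,10,14-tetraenoate, via sodium phosphonoacetate carbanion 3 (not isolated)
Conditions: NaH, THF, 0 °C; then 1, 0 to 50 °C; 2Z isomer removed on AgNO3–SiO2
Reagents that add atoms: none
Why: Horner–Wadsworth–Emmons olefination of the methyl ketone gives mainly the 2E enoate (about 4:1), and the 2Z isomer is removed because it would give the wrong C13 configuration in step 2; no stereocentre is formed.

Step 2
Reactants: 4 methyl (2E,6E,10E)-3,7,11,15-tetramethylhexadeca-2,6,10,14-tetraenoate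
Product: 5 methyl (3S,6E,10E)-3,7,11,15-tetramethylhexadeca-6,10,14-trienoate
Conditions: Cu(OAc)2·H2O (3 mol %), (R)-DTBM-SEGPHOS (3 mol %), (EtO)2MeSiH, t-BuOH, toluene, 0 °C to rt
Reagents that add atoms: none
Why: Copper hydride asymmetric conjugate reduction of the E-enoate (ligand-controlled hydride delivery to the β-carbon, then protonation by t-BuOH) sets the future C13 as S with the (R)-ligand/E-enoate pairing, as recalled from the literature and to be confirmed by optical rotation (the S ligand gives 3R), and the isolated trisubstituted alkenes are inert.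

Step 3
Reactants: 5 methyl (3S,6E,10E)-3,7,11,15-tetramethylhexadeca-6,10,14-trienoate
Product: 6 methyl (3S,6E,10E,14E)-16-hydroxy-3,7,11,15-tetramethylhexadeca-6,10,14-trienoate
Conditions: SeO2 (0.3 equiv), t-BuOOH, salicylic acid (10 mol %), CH2Cl2, 0 °C to rt, stopped at partial conversion
Reagents that add atoms: tert-butyl hydroperoxide, CC(C)(C)OO (terminal oxidant; the oxygen is passed on by catalytic selenium dioxide, O=[Se]=O)
Why: Sharpless–Umbreit allylic oxidation (ene reaction then [2,3]-shift) is selective for the E-methyl of the terminal isopropylidene, so the hydroxymethyl carbon that becomes C18 is placed trans to the chain.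

Step 4
Reactants: 6 methyl (3S,6E,10E,14E)-16-hydroxy-3,7,11,15-tetramethylhexadeca-6,10,14-trienoate
Product: 7 methyl (3S,6E,10E)-13-[(2S,3S)-3-(hydroxymethyl)-3-methyloxiran-2-yl]-3,7,11-trimethyltrideca-6,10-dienoate
Conditions: Ti(OiPr)4 (10 mol %), L-(+)-diethyl tartrate (12 mol %), t-BuOOH, 4 Å MS, CH2Cl2, −20 °C
Reagents that add atoms: tert-butyl hydroperoxide, CC(C)(C)OO
Why: Sharpless asymmetric epoxidation touches only the allylic-alcohol alkene and, with L-(+)-tartrate, gives the (2S,3S)-epoxy alcohol by reagent control, the oxirane CH carbon being the future C3.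

Step 5
Reactants: 7 methyl (3S,6E,10E)-13-[(2S,3S)-3-(hydroxymethyl)-3-methyloxiran-2-yl]-3,7,11-trimethyltrideca-6,10-dienoate
Product: 10 methyl (3S,4R,5R,9S,10R,13S)-3β,18-dihydroxylabd-8(17)-en-15-oate, via silylated epoxy alcohol 8 (not isolated), via bis-silyl ether 9 (not isolated)
Conditions: Cp2TiCl2 (20 mol %), Mn dust, Me3SiCl, 2,4,6-collidine, THF (0.02 M), rt; then K2CO3, MeOH
Reagents that add atoms: none
Why: After in-situ silylation of the primary hydroxyl, Nugent–RajanBabu epoxide homolysis by Cp2TiCl (trivalent titanium) gives the tertiary C4 radical, which closes ring A then ring B by a 6-endo/6-endo radical polyene cyclization through a chair–chair array (E-alkenes give 10β-CH3, 5α-H and the equatorial 9β side chain; the equatorial C3–OTi group from the Sharpless epoxide relays absolute configuration; the bulkier CH2OSiMe3 arm on the planar C4 radical is expected to take the equatorial 4α site, leaving 4β-CH3, though this preference is the least secure selectivity of the route), and the final C8 radical is drained by Cp2TiCl to the exocyclic alkene.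

Step 6
Reactants: 10 methyl (3S,4R,5R,9S,10R,13S)-3β,18-dihydroxylabd-8(17)-en-15-oate
Product: 12 methyl (3S,4R,5R,9S,10R,13S)-3β,18-(thiocarbonyldioxy)labd-8(17)-en-15-oate (cyclic thionocarbonate), via mono-imidazolide 11 (not isolated)
Conditions: 1,1'-thiocarbonyldiimidazole, DMAP (cat.), toluene, 110 °C
Reagents that add atoms: 1,1'-thiocarbonyldiimidazole, S=C(n1ccnc1)n1ccnc1
Why: Thiocarbonyl transfer acylates the primary hydroxyl first and then closes on the hindered 3β-hydroxyl to give the six-membered cyclic thionocarbonate of the diequatorial 1,3-diol, with no change at any stereocentre.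

Step 7
Reactants: 12 cyclic 3β,18-thionocarbonate
Product: 14 methyl (4R,5R,9S,10R,13S)-18-hydroxylabd-8(17)-en-15-oate, via stannyl thiocarbonate 13 (not isolated)
Conditions: Bu3SnH, AIBN (cat.), toluene, 110 °C; then K2CO3, MeOH, rt
Reagents that add atoms: none
Why: Barton–McCombie-type radical deoxygenation of a cyclic thionocarbonate: the tin-radical adduct fragments at C3–O to give the secondary C3 radical rather than the primary neopentyl C18 radical, which removes the C3 stereocentre as planned and leaves the 18-oxygen as a stannyl thiocarbonate that mild methanolysis frees without touching the methyl ester.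

Step 8
Reactants: 14 methyl (4R,5R,9S,10R,13S)-18-hydroxylabd-8(17)-en-15-oate
Product: 16 (4R,5R,9S,10R,13S)-15-methoxy-15-oxolabd-8(17)-en-18-oic acid, via 18-aldehyde 15 (not isolated)
Conditions: CrO3, H2SO4, H2O, acetone, 0 °C
Reagents that add atoms: water, O
Why: Jones oxidation takes the neopentyl primary alcohol through the aldehyde hydrate to the acid; the quaternary C4 cannot epimerise, and the exocyclic alkene and methyl ester tolerate the short, cold exposure.

Step 9
Reactants: 16 (4R,5R,9S,10R,13S)-15-methoxy-15-oxolabd-8(17)-en-18-oic acid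
Product: 17 dimethyl (4R,5R,9S,10R,13S)-labd-8(17)-ene-15,18-dioate
Conditions: Me3SiCHN2, toluene–MeOH (4:1), rt
Reagents that add atoms: (trimethylsilyl)diazomethane, C[Si](C)(C)C=[N+]=[N-]
Why: Diazoalkane O-methylation alkylates the carboxylate oxygen and is therefore insensitive to the steric shielding of the acid at quaternary C4.

Step 10
Reactants: 17 dimethyl (4R,5R,9S,10R,13S)-labd-8(17)-ene-15,18-dioate
Product: 19 (4R,5R,9S,10R,13S)-18-methoxy-18-oxolabd-8(17)-en-15-oic acid (target), via lithium carboxylate 18 (not isolated)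
Conditions: LiOH·H2O (1.5 equiv), THF–MeOH–H2O, rt; then 1 M HCl
Reagents that add atoms: lithium hydroxide, [Li+].[OH-]
Why: Chemoselective saponification: the unhindered primary C15 ester is hydrolysed at room temperature while the C18 ester on quaternary C4 is inert, and no stereocentre is affected.

**Compound list**

1 | (5E,9E)-6,10,14-trimethylpentadeca-5,9,13-trien-2-one (farnesylacetone) | CC(=O)CC/C=C(\C)CC/C=C(\C)CCC=C(C)C | starting material
2 | trimethyl phosphonoacetate | COC(=O)CP(=O)(OC)OC | starting material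
3 | sodium salt of the carbanion of 2 (formed in situ) | COC(=O)[CH-]P(=O)(OC)OC.[Na+] | intermediate
4 | methyl (2E,6E,10E)-3,7,11,15-tetramethylhexadeca-2,6,10,14-tetraenoate (methyl geranylgeranoate) | COC(=O)/C=C(\C)CC/C=C(\C)CC/C=C(\C)CCC=C(C)C | intermediate
5 | methyl (3S,6E,10E)-3,7,11,15-tetramethylhexadeca-6,10,14-trienoate | COC(=O)C[C@@H](C)CC/C=C(\C)CC/C=C(\C)CCC=C(C)C | intermediate
6 | methyl (3S,6E,10E,14E)-16-hydroxy-3,7,11,15-tetramethylhexadeca-6,10,14-trienoate | COC(=O)C[C@@H](C)CC/C=C(\C)CC/C=C(\C)CC/C=C(\C)CO | intermediate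
7 | methyl (3S,6E,10E)-13-[(2S,3S)-3-(hydroxymethyl)-3-methyloxiran-2-yl]-3,7,11-trimethyltrideca-6,10-dienoate | COC(=O)C[C@@H](C)CC/C=C(\C)CC/C=C(\C)CC[C@@H]1O[C@@]1(C)CO | intermediate
8 | trimethylsilyl ether of 7 at the primary hydroxyl (formed in situ) | COC(=O)C[C@@H](C)CC/C=C(\C)CC/C=C(\C)CC[C@@H]1O[C@@]1(C)CO[Si](C)(C)C | intermediate
9 | methyl (3S,4R,5R,9S,10R,13S)-3β,18-bis(trimethylsilyloxy)labd-8(17)-en-15-oate (formed in situ) | C=C1CC[C@@H]2[C@](C)(CC[C@H](O[Si](C)(C)C)[C@@]2(C)CO[Si](C)(C)C)[C@H]1CC[C@H](C)CC(=O)OC | intermediate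
10 | methyl (3S,4R,5R,9S,10R,13S)-3β,18-dihydroxylabd-8(17)-en-15-oate (4α-CH2OH, 4β-CH3, 5α-H, 9α-H, 10β-CH3) | C=C1CC[C@@H]2[C@](C)(CC[C@H](O)[C@@]2(C)CO)[C@H]1CC[C@H](C)CC(=O)OC | intermediate
11 | 18-O-(imidazol-1-ylthiocarbonyl) derivative of 10 (formed in situ) | C=C1CC[C@@H]2[C@](C)(CC[C@H](O)[C@@]2(C)COC(=S)n3ccnc3)[C@H]1CC[C@H](C)CC(=O)OC | intermediate
12 | cyclic 3β,18-thionocarbonate of 10 (1,3-dioxane-2-thione fused at C3–C4) | C=C1CC[C@@H]2[C@](C)(CC[C@H](OC(=S)OC3)[C@]23C)[C@H]1CC[C@H](C)CC(=O)OC | intermediate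
13 | methyl (4R,5R,9S,10R,13S)-18-{[(tributylstannyl)sulfanyl]carbonyloxy}labd-8(17)-en-15-oate (formed in situ) | C=C1CC[C@@H]2[C@](C)(CCC[C@@]2(C)COC(=O)S[Sn](CCCC)(CCCC)CCCC)[C@H]1CC[C@H](C)CC(=O)OC | intermediate
14 | methyl (4R,5R,9S,10R,13S)-18-hydroxylabd-8(17)-en-15-oate | C=C1CC[C@@H]2[C@](C)(CCC[C@@]2(C)CO)[C@H]1CC[C@H](C)CC(=O)OC | intermediate
15 | methyl (4R,5R,9S,10R,13S)-18-oxolabd-8(17)-en-15-oate (formed in situ) | C=C1CC[C@@H]2[C@](C)(CCC[C@@]2(C)C=O)[C@H]1CC[C@H](C)CC(=O)OC | intermediate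
16 | (4R,5R,9S,10R,13S)-15-methoxy-15-oxolabd-8(17)-en-18-oic acid | C=C1CC[C@@H]2[C@](C)(CCC[C@@]2(C)C(=O)O)[C@H]1CC[C@H](C)CC(=O)OC | intermediate
17 | dimethyl (4R,5R,9S,10R,13S)-labd-8(17)-ene-15,18-dioate | C=C1CC[C@@H]2[C@](C)(CCC[C@@]2(C)C(=O)OC)[C@H]1CC[C@H](C)CC(=O)OC | intermediate
18 | lithium (4R,5R,9S,10R,13S)-18-methoxy-18-oxolabd-8(17)-en-15-oate (formed in situ) | C=C1CC[C@@H]2[C@](C)(CCC[C@@]2(C)C(=O)OC)[C@H]1CC[C@H](C)CC(=O)[O-].[Li+] | intermediate
19 | (4R,5R,9S,10R,13S)-18-methoxy-18-oxolabd-8(17)-en-15-oic acid | C=C1CC[C@@H]2[C@](C)(CCC[C@@]2(C)C(=O)OC)[C@H]1CC[C@H](C)CC(=O)O | target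

**Totals and risks**

Total step count: 10. Longest linear sequence: 10 (fully linear from 1).

Steps most likely to fail:

Step 5 (radical bicyclization). Yields for such cascades are moderate, with monocyclic and C8-reduced by-products. The C4 configuration rests on a transition-state preference of a planar radical, not on transfer of epoxide geometry, and steric analysis suggests this preference may be small. Fallback: leave the route at 7 and silylate the primary hydroxyl (t-BuMe2SiCl, imidazole) to the epoxy silyl ether F1. Cyclize it in the cationic mode (MeAlCl2, CH2Cl2, −78 °C), where the epoxide opens in concert with attack of the C5=C10 alkene, so the E-disposed CH2OSi arm is delivered equatorially by geometry. After removal of the endocyclic alkene isomers on AgNO3-impregnated silica this gives the 3β-hydroxy 18-silyl ether F2, and Bu4NF returns to diol 10.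

Step 7 (regioselective deoxygenation). Fragmentation of the cyclic thionocarbonate could partly cleave the C18–O bond or stall. Fallback: set out from diol 10 and differentiate the hydroxyls instead. t-BuPh2SiCl/imidazole silylates only the primary hydroxyl to the 18-silyl ether F3, NaH/CS2/MeI gives the 3β-xanthate F4, Bu3SnH/AIBN gives the 3-deoxy silyl ether F5, and Bu4NF rejoins the route at alcohol 14.

Step 3 (SeO2 oxidation). Regioselectivity among three trisubstituted alkenes and over-oxidation limit the yield. Fallback: set out from 5. NBS in aqueous THF gives the terminal bromohydrin F6 (selective for the terminal alkene), K2CO3/MeOH closes it to the terminal epoxide F7, and HIO4 cleaves this to the trisnor aldehyde F8. Wittig olefination with Ph3P=C(CH3)CHO gives the E-enal F9, and NaBH4/CeCl3·7H2O reduction rejoins the route at allylic alcohol 6.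

Further compounds
F1 | step 5 | methyl (3S,6E,10E)-13-[(2S,3S)-3-{[(tert-butyldimethylsilyl)oxy]methyl}-3-methyloxiran-2-yl]-3,7,11-trimethyltrideca-6,10-dienoate | COC(=O)C[C@@H](C)CC/C=C(\C)CC/C=C(\C)CC[C@@H]1O[C@@]1(C)CO[Si](C)(C)C(C)(C)C
F2 | step 5 | methyl (3S,4R,5R,9S,10R,13S)-18-[(tert-butyldimethylsilyl)oxy]-3β-hydroxylabd-8(17)-en-15-oate | C=C1CC[C@@H]2[C@](C)(CC[C@H](O)[C@@]2(C)CO[Si](C)(C)C(C)(C)C)[C@H]1CC[C@H](C)CC(=O)OC
F3 | step 7 | methyl (3S,4R,5R,9S,10R,13S)-18-[(tert-butyldiphenylsilyl)oxy]-3β-hydroxylabd-8(17)-en-15-oate | C=C1CC[C@@H]2[C@](C)(CC[C@H](O)[C@@]2(C)CO[Si](c3ccccc3)(c3ccccc3)C(C)(C)C)[C@H]1CC[C@H](C)CC(=O)OC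
F4 | step 7 | methyl (3S,4R,5R,9S,10R,13S)-18-[(tert-butyldiphenylsilyl)oxy]-3β-{[(methylsulfanyl)carbonothioyl]oxy}labd-8(17)-en-15-oate | C=C1CC[C@@H]2[C@](C)(CC[C@H](OC(=S)SC)[C@@]2(C)CO[Si](c3ccccc3)(c3ccccc3)C(C)(C)C)[C@H]1CC[C@H](C)CC(=O)OC
F5 | step 7 | methyl (4R,5R,9S,10R,13S)-18-[(tert-butyldiphenylsilyl)oxy]labd-8(17)-en-15-oate | C=C1CC[C@@H]2[C@](C)(CCC[C@@]2(C)CO[Si](c3ccccc3)(c3ccccc3)C(C)(C)C)[C@H]1CC[C@H](C)CC(=O)OC
F6 | step 3 | methyl (3S,6E,10E)-14-bromo-15-hydroxy-3,7,11,15-tetramethylhexadeca-6,10-dienoate (both C14 epimers) | COC(=O)C[C@@H](C)CC/C=C(\C)CC/C=C(\C)CCC(Br)C(C)(C)O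
F7 | step 3 | methyl (3S,6E,10E)-13-(3,3-dimethyloxiran-2-yl)-3,7,11-trimethyltrideca-6,10-dienoate (both oxirane epimers) | COC(=O)C[C@@H](C)CC/C=C(\C)CC/C=C(\C)CCC1OC1(C)C
F8 | step 3 | methyl (3S,6E,10E)-3,7,11-trimethyl-14-oxotetradeca-6,10-dienoate | COC(=O)C[C@@H](C)CC/C=C(\C)CC/C=C(\C)CCC=O
F9 | step 3 | methyl (3S,6E,10E,14E)-3,7,11,15-tetramethyl-16-oxohexadeca-6,10,14-trienoate | COC(=O)C[C@@H](C)CC/C=C(\C)CC/C=C(\C)CC/C=C(\C)C=O
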